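(The readings come from a simulation on assumed constants; the scatter is artificial.)

If each D costs one Z, then the L that finds no Z is a leftover, 10.0 % of the L charged in these flasks. Its counterpart is the ceiling, 90.0 %, the Z charged over the L charged, with Z as the limiting reagent.

| flask | L | Z | E | temperature | remark | time |
|---|---|---|---|---|---|---|
| ochre | 0.20 M | 0.18 M | 1 M | 65 °C | run made earlier |  |
| violet | 0.28 M | 0.18 M | 1 M | 80 °C | run made earlier |  |
| green | 0.44 M | 0.18 M | 1 M | 65 °C | run made earlier |  |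
| birch | 0.20 M | 0.180 M (fed, over 8.0 min) | 1.00 M | 80 °C | all else is in the flask from the start; the feed brings no volume worth counting | 12 min |
| alder | 0.20 M | 0.180 M | 1.00 M |  | everything together at the start at 60 °C, warmed to 80 °C at 8.0 min | 12 min |
| elm | 0.20 M (fed, over 8.0 min) | 0.180 M | 1.00 M |  | the addition at 60 °C, then warmed to 80 °C; the feed brings no volume worth counting | 12 min |
| ash | 0.20 M | 0.180 M | 1.00 M | 80 °C | everything together at the start | 12 min |

| run | time / min | D / % | X / % | L / % |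
|---|---|---|---|---|
| ochre | 1.00 | 2.1 | 10.5 | 84.2 |
| ochre | 2.00 | 4.1 | 9.1 | 76.3 |
| ochre | 4.00 | 9.3 | 8.8 | 68.0 |
| ochre | 8.00 | 18.3 | 7.1 | 60.1 |
| ochre | 15.0 | 31.7 | 6.3 | 54.0 |
| violet | 1.00 | 10.1 | 12.5 | 70.1 |
| violet | 2.00 | 19.4 | 11.1 | 63.2 |
| violet | 4.00 | 33.6 | 6.9 | 54.9 |
| violet | 8.00 | 51.6 | 2.6 | 47.0 |
| violet | 15.0 | 60.4 | 1.2 | 39.5 |
| green | 3.00 | 6.8 | 9.5 | 79.6 |
| green | 8.00 | 12.9 | 6.8 | 71.5 |
| green | 12.0 | 19.9 | 4.3 | 72.9 |
| green | 20.0 | 27.6 | 3.0 | 68.1 |
| green | 30.0 | 35.0 | 2.2 | 63.5 |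

(readings scatter by 1 percentage point)

- what was read earlier has a scatter of 1 percentage point, one standard deviation

* which flask leads in amount of D, in percent of the L charged ("all alike" within 1.5 percentage points) (birch / alder / elm / ash / all alike)
* how much D is there at the end, in percent of the L charged: birch
* how much D is there at the end, in percent of the L charged: alder
* how much D is there at the end, in percent of the L charged: elm
* how much D is there at the end, in percent of the L charged: ash

I doubt the one-for-one guess, so I test it on violet, where the ceiling is 64.3 %. Two Z per D give violet a ceiling of 32.1 %, yet it reads 60.4 % at 15.0 min, just under one-for-one. The guess stands.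

But a ceiling is no figure for 12 min. The four flasks share it, and ochre, with the same ceiling, reads 31.7 % at 15.0 min. So I ask what share of the ceiling heat brings. Violet reads 51.6 % at 8.00 min, a share of 80.3 %.

Violet has more L, though. If Z is used in step with L, the 12 min of ash counts as 8.57 min of violet's time, against the 8.00 min of that reading. So I commit to 72.2 % for ash.

Does ash lead? Alder and elm stay at 60 °C for 8.0 min of the 12 min. At 1.00 min, ochre at 65 °C reads 2.1 % against 10.1 % for violet at 80 °C, a factor of 4.81, while their charges of L differ by a factor of 1.40. Birch is hot but receives its Z over 8.0 min, so I put ash first.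

The forecast names ash as the leader, with birch 58 %, alder 47 %, elm 44 % and ash 67 %, and it reasons “Feeding Z keeps X low”. My figure for ash stands above its figure.

The flasks give birch 59.7 %, alder 44.4 %, elm 41.6 % and ash 69.2 %, so ash leads, and each forecast value holds within its tolerance.

    Q + Z ⇌ E + G (K = 4.40, k = 0.200 M⁻¹ s⁻¹, Ea = 65.0 kJ mol⁻¹, ΔH = 3.00 kJ mol⁻¹)
    X + Z ⇌ E + Q (K = 6.30, k = 0.220 M⁻¹ s⁻¹, Ea = 54.0 kJ mol⁻¹, ΔH = −53.0 kJ mol⁻¹)
    L + Z ⇌ E + X (K = 4.50, k = 0.0720 M⁻¹ s⁻¹, Ea = 81.0 kJ mol⁻¹, ΔH = 34.0 kJ mol⁻¹)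
    E + X → D (k = 0.0140 M⁻¹ s⁻¹, Ea = 85.0 kJ mol⁻¹)
    G + Z ⇌ E + J (K = 24.0, k = 0.0280 M⁻¹ s⁻¹, Ea = 81.0 kJ mol⁻¹, ΔH = −77.0 kJ mol⁻¹)
    (constants at 80 °C)

Q, G and J, complexes with more exchanged than X, together hold 1.13 % of the charge in ash at 12.0 min, and ash reaches 89.9 % of D at 120 min, close to its ceiling of 90.0 %. A neighbour of ash, charged with 0.80 M of L and the same Z, has a ceiling of 22.5 % and a leftover of 77.5 %. At 12.0 min this neighbour holds 22.4 % of D, with Z down to 0.0715 % of its own charge and L at 77.6 %.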